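## Retrosynthetic overview

1. Numbering used below: carbocycle C5(CMe2CO2H)–C6–C7–C8(Me)(O)–C9(H)–C10(Me)(CH2CO2H); pyran ring O–C8–C9–C11–C12–C13(Me)(CH=CH2); C4 is the CMe2 carbon and C1 the CH2 of CH2CO2H.
2. Pyran ring last: the C13–O bond comes from selenoetherification of the C8 tertiary alcohol onto a C13=C14 alkene, and selenoxide elimination then gives the vinyl group (sets C13).
3. C8–CH3 by Grignard addition; C13=C14 by Wittig olefination; C9–C11 by Mukaiyama–Michael addition of a regiodefined enol silane to methyl vinyl ketone.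
4. Six-membered carbocycle by one-carbon ring expansion of a 2,2,3-trisubstituted cyclopentanone: the 1,2-shift of the quaternary C10 in a β-oxido carbenoid inserts C9 between C8 and C10 and delivers the C8=C9 enol silane.
5. Cyclopentanone from cyclopent-2-enone: catalytic asymmetric Mukaiyama–Michael addition of the isobutyrate ketene silyl acetal (C5), then α-alkylation with methyl bromoacetate and with MeI (C10). Ring order: five-membered carbocycle, six-membered carbocycle, pyran.

Assumption: the catalyst of step 2, N-protonated (S)-3,3-diphenyl-1-(2-methylphenyl)tetrahydro-1H,3H-pyrrolo[1,2-c][1,3,2]oxazaborole triflimide, is taken to give the (S)-adduct by analogy with cyclohex-2-enone; if the sense is the opposite, its mirror image is used.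

## Route

Step 1
Reactants: 1 methyl 2-methylpropanoate
Product: 3 1-methoxy-2-methyl-1-(trimethylsilyloxy)prop-1-ene, via lithium ester enolate 2 (not isolated)
Conditions: LiN(i-Pr)2, THF, −78 °C; TMSCl, −78 → 25 °C
Reagents that add atoms: chlorotrimethylsilane, C[Si](C)(C)Cl
Why: Kinetic deprotonation and O-silylation of the ester enolate (silyl ketene acetal formation) is standard for an isobutyrate at −78 °C; no stereocentre is formed.

Step 2
Reactants: 3 1-methoxy-2-methyl-1-(trimethylsilyloxy)prop-1-ene; 4 cyclopent-2-en-1-one; 5 methyl bromoacetate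
Product: 7 methyl 2-[(1S,2R)-2-(2-methoxy-2-oxoethyl)-3-oxocyclopentyl]-2-methylpropanoate, via silyl enol ether 6 (not isolated)
Conditions: [C24H25BNO][N(SO2CF3)2] (S-oxazaborolidinium triflimide, 20 mol%), Ph3PO (25 mol%), toluene, −20 °C; then 5, BnMe3N+F−, THF, −20 → 25 °C
Reagents that add atoms: none
Why: The chiral oxazaborolidinium-catalysed Mukaiyama–Michael addition sets C5 (the enone is bound to the cationic boron and the aryl group shields one face of the β-carbon), and fluoride then releases the regiodefined enolate from 6, which the bromoacetate alkylates on the face away from the new CMe2CO2Me group (regiospecific enol-silane alkylation), giving the 2,3-trans product.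

Step 3
Reactants: 7 methyl 2-[(1S,2R)-2-(2-methoxy-2-oxoethyl)-3-oxocyclopentyl]-2-methylpropanoate
Product: 9 methyl 2-[(1S,2S)-2-(2-methoxy-2-oxoethyl)-2-methyl-3-oxocyclopentyl]-2-methylpropanoate, via potassium enolate 8 (not isolated)
Conditions: KH (0.95 equiv), THF, 25 °C; MeI, −20 °C
Reagents that add atoms: iodomethane, CI
Why: Under equilibrating conditions the more substituted enolate 8 predominates (thermodynamic enolate alkylation) and MeI attacks it anti to the neighbouring CMe2CO2Me group, so at the quaternary C10 the methyl ends trans and the CH2CO2Me group cis to that group.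

Step 4
Reactants: 9 methyl 2-[(1S,2S)-2-(2-methoxy-2-oxoethyl)-2-methyl-3-oxocyclopentyl]-2-methylpropanoate
Product: 13 methyl 2-[(1S,2S)-2-(2-methoxy-2-oxoethyl)-2-methyl-4-(trimethylsilyloxy)cyclohex-3-en-1-yl]-2-methylpropanoate, via lithium dibromomethyl carbinolate 10 (not isolated), via magnesium carbenoid 11 (not isolated), via magnesium enolate 12 (not isolated)
Conditions: CH2Br2, lithium 2,2,6,6-tetramethylpiperidide, THF, −78 °C; i-PrMgCl·LiCl, −78 → −20 °C; TMSCl, Et3N, 0 °C
Reagents that add atoms: dibromomethane, BrCBr; chlorotrimethylsilane, C[Si](C)(C)Cl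
Why: Proposed new method: a magnesium β-oxido carbenoid one-carbon ring expansion run on a diester ketone, with migration of a fully substituted carbon and direct capture of the enolate as its silyl ether: LiCHBr2 adds to the ketone, Br/Mg exchange with i-PrMgCl·LiCl (fast at −78 °C, expected to spare the methyl esters) gives carbenoid 11, in which the oxido group pushes the anti-periplanar and more electron-rich C8–C10 bond onto the carbenoid carbon with loss of bromide (1,2-shift with retention at C10, inserting C9 between C8 and C10) to give only the C8=C9 enolate 12, which TMSCl traps on oxygen; the closest known reaction type is the dibromomethyllithium/butyllithium β-oxido carbenoid ring enlargement of cycloalkanones together with the sulfoxide–magnesium exchange homologation of ketones, and this combination of exchange reagent, ester-bearing substrate and quaternary migrating carbon has not been shown.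

Step 5
Reactants: 13 methyl 2-[(1S,2S)-2-(2-methoxy-2-oxoethyl)-2-methyl-4-(trimethylsilyloxy)cyclohex-3-en-1-yl]-2-methylpropanoate; 14 but-3-en-2-one
Product: 16 methyl 2-[(1S,2S,3R)-2-(2-methoxy-2-oxoethyl)-2-methyl-4-oxo-3-(3-oxobutyl)cyclohexyl]-2-methylpropanoate, via side-chain silyl enol ether 15 (not isolated)
Conditions: Sc(OTf)3 (10 mol%), CH2Cl2, −78 → −40 °C; 1 M HCl, THF, 0 °C
Reagents that add atoms: none
Why: In this Sc(OTf)3-catalysed Mukaiyama–Michael addition the enol silane reacts through the half-chair with CMe2CO2Me pseudo-equatorial and CH2CO2Me pseudo-axial, so the enone adds at C9 along the axial trajectory anti to CH2CO2Me (the other face would be syn-axial to CMe2CO2Me), which places the 3-oxobutyl chain cis to the C10 methyl by C–C bond formation and not by a protonation.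

Step 6
Reactants: 16 methyl 2-[(1S,2S,3R)-2-(2-methoxy-2-oxoethyl)-2-methyl-4-oxo-3-(3-oxobutyl)cyclohexyl]-2-methylpropanoate
Product: 17 methyl 2-[(1S,2S,3R)-2-(2-methoxy-2-oxoethyl)-2-methyl-3-(3-methylpent-3-en-1-yl)-4-oxocyclohexyl]-2-methylpropanoate (E/Z mixture)
Conditions: EtPPh3Br, KN(SiMe3)2, THF, 0 °C; then 16 (ylide 1.05 equiv), −78 → 0 °C
Reagents that add atoms: ethyltriphenylphosphonium bromide, CC[P+](c1ccccc1)(c1ccccc1)c1ccccc1.[Br-]
Why: Wittig olefination with a non-stabilised ylide is much faster at the unhindered methyl ketone than at the ring ketone flanked by substituted carbons, and the E/Z ratio does not matter because the C14 geometry is erased in step 8.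

Step 7
Reactants: 17 methyl 2-[(1S,2S,3R)-2-(2-methoxy-2-oxoethyl)-2-methyl-3-(3-methylpent-3-en-1-yl)-4-oxocyclohexyl]-2-methylpropanoate
Product: 19 methyl 2-[(1S,2S,3R,4R)-4-hydroxy-2-(2-methoxy-2-oxoethyl)-2,4-dimethyl-3-(3-methylpent-3-en-1-yl)cyclohexyl]-2-methylpropanoate, via bromomagnesium alkoxide 18 (not isolated)
Conditions: MeMgBr, LaCl3·2LiCl (30 mol%), THF, −40 °C; AcOH, −40 °C
Reagents that add atoms: methylmagnesium bromide, C[Mg]Br
Why: In this LaCl3-promoted Grignard 1,2-addition (ketone far faster than the hindered esters at −40 °C) the ring sits in the chair with CMe2CO2Me equatorial, where the axial CH2CO2Me on C10 blocks the axial trajectory at C8, so methyl enters equatorially on the face of the C9 chain and the C10 methyl to give the axial tertiary alcohol, and the cold AcOH quench prevents lactonisation onto the nearby ester.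

Step 8
Reactants: 19 methyl 2-[(1S,2S,3R,4R)-4-hydroxy-2-(2-methoxy-2-oxoethyl)-2,4-dimethyl-3-(3-methylpent-3-en-1-yl)cyclohexyl]-2-methylpropanoate
Product: 22 methyl 2-[(2R,4aR,5S,6S,8aR)-2-ethenyl-5-(2-methoxy-2-oxoethyl)-2,5,8a-trimethyloctahydro-2H-chromen-6-yl]-2-methylpropanoate, via selenide 20 (not isolated), via selenoxide 21 (not isolated)
Conditions: PhSeCl, pyridine, CH2Cl2, −78 → 0 °C; 30% H2O2, 0 → 25 °C
Reagents that add atoms: none
Why: Phenylselenoetherification (irreversible 6-exo Markovnikov anti addition of the tertiary alcohol and PhSe+ across the trisubstituted alkene) is followed by selenoxide syn-elimination, which can only take a methyl hydrogen and so gives the vinyl group; in the chair-like transition state the bulky CH(SePh)CH3 terminus is equatorial and the C13 methyl axial, which sets C13, while the trans ring fusion is already fixed by C8 and C9.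

Step 9
Reactants: 22 methyl 2-[(2R,4aR,5S,6S,8aR)-2-ethenyl-5-(2-methoxy-2-oxoethyl)-2,5,8a-trimethyloctahydro-2H-chromen-6-yl]-2-methylpropanoate
Product: 24 2-[(2R,4aR,5S,6S,8aR)-5-(carboxymethyl)-2-ethenyl-2,5,8a-trimethyloctahydro-2H-chromen-6-yl]-2-methylpropanoic acid, via dipotassium dicarboxylate 23 (not isolated)
Conditions: KOH (10 equiv), MeOH–H2O, 80 °C; 1 M HCl to pH 3, 0 °C
Reagents that add atoms: potassium hydroxide, [K+].[OH-]
Why: Saponification of both methyl esters (forcing conditions for the hindered one) leaves the base-stable tertiary allylic ether untouched, and brief cold acidification releases the diacid without ionising that ether; no stereocentre is touched.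

## Compound list

1 | methyl 2-methylpropanoate | CC(C)C(=O)OC | starting material
2 | lithium 1-methoxy-2-methylprop-1-en-1-olate (enolate of 1) | [Li+].[O-]C(OC)=C(C)C | intermediate
3 | 1-methoxy-2-methyl-1-(trimethylsilyloxy)prop-1-ene | COC(O[Si](C)(C)C)=C(C)C | intermediate
4 | cyclopent-2-en-1-one | O=C1C=CCC1 | starting material
5 | methyl bromoacetate | BrCC(=O)OC | starting material
6 | methyl 2-methyl-2-[(1S)-3-(trimethylsilyloxy)cyclopent-2-en-1-yl]propanoate | C[Si](C)(C)OC1=C[C@@H](C(C)(C)C(=O)OC)CC1 | intermediate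
7 | methyl 2-[(1S,2R)-2-(2-methoxy-2-oxoethyl)-3-oxocyclopentyl]-2-methylpropanoate (2,3-trans) | O=C1[C@H](CC(=O)OC)[C@@H](C(C)(C)C(=O)OC)CC1 | intermediate
8 | potassium enolate of 7 toward the carbon bearing CH2CO2Me | [K+].[O-]C1=C(CC(=O)OC)[C@@H](C(C)(C)C(=O)OC)CC1 | intermediate
9 | methyl 2-[(1S,2S)-2-(2-methoxy-2-oxoethyl)-2-methyl-3-oxocyclopentyl]-2-methylpropanoate (ring methyl trans to CMe2CO2Me) | O=C1[C@@](C)(CC(=O)OC)[C@@H](C(C)(C)C(=O)OC)CC1 | intermediate
10 | lithium alkoxide of the 1-(dibromomethyl)cyclopentanol from 9 (carbinol carbon: either configuration) | [Li+].[O-]C1(C(Br)Br)[C@@](C)(CC(=O)OC)[C@@H](C(C)(C)C(=O)OC)CC1 | intermediate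
11 | magnesium carbenoid, the bromo(chloromagnesio)methyl carbinolate from 10 | [Li+].[O-]C1(C(Br)[Mg]Cl)[C@@](C)(CC(=O)OC)[C@@H](C(C)(C)C(=O)OC)CC1 | intermediate
12 | chloromagnesium C8=C9 enolate of the ring-expanded cyclohexanone | Cl[Mg]OC1=C[C@@](C)(CC(=O)OC)[C@@H](C(C)(C)C(=O)OC)CC1 | intermediate
13 | methyl 2-[(1S,2S)-2-(2-methoxy-2-oxoethyl)-2-methyl-4-(trimethylsilyloxy)cyclohex-3-en-1-yl]-2-methylpropanoate | C[Si](C)(C)OC1=C[C@@](C)(CC(=O)OC)[C@@H](C(C)(C)C(=O)OC)CC1 | intermediate
14 | but-3-en-2-one | CC(=O)C=C | starting material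
15 | side-chain trimethylsilyl enol ether of 16 (E/Z mixture) | C[Si](C)(C)OC(C)=CC[C@@H]1[C@@](C)(CC(=O)OC)[C@@H](C(C)(C)C(=O)OC)CCC1=O | intermediate
16 | methyl 2-[(1S,2S,3R)-2-(2-methoxy-2-oxoethyl)-2-methyl-4-oxo-3-(3-oxobutyl)cyclohexyl]-2-methylpropanoate | CC(=O)CC[C@@H]1[C@@](C)(CC(=O)OC)[C@@H](C(C)(C)C(=O)OC)CCC1=O | intermediate
17 | methyl 2-[(1S,2S,3R)-2-(2-methoxy-2-oxoethyl)-2-methyl-3-(3-methylpent-3-en-1-yl)-4-oxocyclohexyl]-2-methylpropanoate (E/Z mixture) | CC=C(C)CC[C@@H]1[C@@](C)(CC(=O)OC)[C@@H](C(C)(C)C(=O)OC)CCC1=O | intermediate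
18 | bromomagnesium alkoxide of 19 | CC=C(C)CC[C@@H]1[C@@](C)(CC(=O)OC)[C@@H](C(C)(C)C(=O)OC)CC[C@@]1(C)O[Mg]Br | intermediate
19 | methyl 2-[(1S,2S,3R,4R)-4-hydroxy-2-(2-methoxy-2-oxoethyl)-2,4-dimethyl-3-(3-methylpent-3-en-1-yl)cyclohexyl]-2-methylpropanoate (E/Z mixture) | CC=C(C)CC[C@@H]1[C@@](C)(CC(=O)OC)[C@@H](C(C)(C)C(=O)OC)CC[C@@]1(C)O | intermediate
20 | methyl 2-[(2R,4aR,5S,6S,8aR)-5-(2-methoxy-2-oxoethyl)-2,5,8a-trimethyl-2-[1-(phenylselanyl)ethyl]octahydro-2H-chromen-6-yl]-2-methylpropanoate (CHSe carbon: mixture) | CC([Se]c3ccccc3)[C@@]1(C)CC[C@@H]2[C@@](C)(CC(=O)OC)[C@@H](C(C)(C)C(=O)OC)CC[C@@]2(C)O1 | intermediate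
21 | selenoxide of 20 | CC([Se](=O)c3ccccc3)[C@@]1(C)CC[C@@H]2[C@@](C)(CC(=O)OC)[C@@H](C(C)(C)C(=O)OC)CC[C@@]2(C)O1 | intermediate
22 | methyl 2-[(2R,4aR,5S,6S,8aR)-2-ethenyl-5-(2-methoxy-2-oxoethyl)-2,5,8a-trimethyloctahydro-2H-chromen-6-yl]-2-methylpropanoate | C=C[C@@]1(C)CC[C@@H]2[C@@](C)(CC(=O)OC)[C@@H](C(C)(C)C(=O)OC)CC[C@@]2(C)O1 | intermediate
23 | dipotassium salt of 24 | C=C[C@@]1(C)CC[C@@H]2[C@@](C)(CC(=O)[O-])[C@@H](C(C)(C)C(=O)[O-])CC[C@@]2(C)O1.[K+].[K+] | intermediate
24 | 2-[(2R,4aR,5S,6S,8aR)-5-(carboxymethyl)-2-ethenyl-2,5,8a-trimethyloctahydro-2H-chromen-6-yl]-2-methylpropanoic acid | C=C[C@@]1(C)CC[C@@H]2[C@@](C)(CC(=O)O)[C@@H](C(C)(C)C(=O)O)CC[C@@]2(C)O1 | target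

## Step count and risks

Total step count: 9. Longest linear sequence: 9 steps (1 to 24).

Three steps most likely to fail:

Step 3 (regioselective methylation). The enolate may form toward the ring CH2 instead, or the product may be methylated twice. Fallback, setting out from 4 and coming back at 9: 4 is iodinated (I2, pyridine, CCl4) to 2-iodocyclopent-2-en-1-one F1, which is coupled with BrZnCH2CO2Me (from 5 and zinc) under Pd(PPh3)4 catalysis to methyl 2-(5-oxocyclopent-1-en-1-yl)acetate F2. The oxazaborolidinium-catalysed Mukaiyama–Michael addition of 3 to F2 (with the catalyst enantiomer that delivers the drawn configuration from this enone) then gives the fully substituted silyl enol ether F3 as the only regioisomer, and BnMe3N+F−/MeI methylates it anti to the CMe2CO2Me group to give 9.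

Step 4 (the proposed new ring expansion). The carbenoid reagents may attack the esters, carbinolate 10 may lactonise, or the ring CH2 may migrate instead of C10. Fallback with known chemistry, setting out from 7 and coming back at 13: TESCl, NaI and Et3N in MeCN convert 7 into the more substituted triethylsilyl enol ether F4 (the minor regioisomer is removed), and Et2Zn/CH2I2 cyclopropanation gives the triethylsilyloxy bicyclo[3.1.0]hexane F5. FeCl3 in DMF at 0 °C opens F5 by alkoxy-radical β-scission of the ring-fusion bond to the ring-expanded tertiary β-chloro ketone F6 (Saegusa–Ito ring expansion), and NaOAc in MeOH eliminates HCl to the 3,4-disubstituted cyclohex-2-enone F7. Me2CuLi with TMSCl in THF at −78 °C adds methyl to the β-carbon anti to the CMe2CO2Me group and the enolate is silylated, which gives 13.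

Step 7 (methyl addition at C8). The facial preference rests on a conformational argument with both faces hindered, the ketone may not react, or the alkoxide may lactonise. Fallback, setting out from 17 and coming back at 19: dimethylsulfoxonium methylide (Me3S(O)I, NaH, DMSO) adds reversibly to 17 and closes the spiro-epoxide F8 from the more stable betaine, with the new C–C bond equatorial, so the C8 face is set under thermodynamic instead of kinetic control. MgI2 in Et2O opens F8 at the CH2 terminus to the iodohydrin F9, and Bu3SnH with AIBN in benzene replaces iodine by hydrogen to give 19.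

## Further compounds

F1 | step 3 | 2-iodocyclopent-2-en-1-one | O=C1CCC=C1I
F2 | step 3 | methyl 2-(5-oxocyclopent-1-en-1-yl)acetate | COC(=O)CC1=CCCC1=O
F3 | step 3 | methyl 2-[(1S)-2-(2-methoxy-2-oxoethyl)-3-(trimethylsilyloxy)cyclopent-2-en-1-yl]-2-methylpropanoate | C[Si](C)(C)OC1=C(CC(=O)OC)[C@@H](C(C)(C)C(=O)OC)CC1
F4 | step 4 | methyl 2-[(1S)-2-(2-methoxy-2-oxoethyl)-3-(triethylsilyloxy)cyclopent-2-en-1-yl]-2-methylpropanoate | CC[Si](CC)(CC)OC1=C(CC(=O)OC)[C@@H](C(C)(C)C(=O)OC)CC1
F5 | step 4 | triethylsilyloxy bicyclo[3.1.0]hexane from F4 (cyclopropane carbons: configuration not assigned) | CC[Si](CC)(CC)OC12CC1(CC(=O)OC)[C@@H](C(C)(C)C(=O)OC)CC2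
F6 | step 4 | ring-expanded 3-chloro-3-(2-methoxy-2-oxoethyl)cyclohexanone bearing CMe2CO2Me at C4 (chloride carbon: mixture) | O=C1CC(Cl)(CC(=O)OC)[C@@H](C(C)(C)C(=O)OC)CC1
F7 | step 4 | methyl 2-[(1S)-2-(2-methoxy-2-oxoethyl)-4-oxocyclohex-2-en-1-yl]-2-methylpropanoate | O=C1C=C(CC(=O)OC)[C@@H](C(C)(C)C(=O)OC)CC1
F8 | step 7 | spiro-epoxide of 17 at C8 (CH2 on the face of the C9 chain) | CC=C(C)CC[C@@H]1[C@@](C)(CC(=O)OC)[C@@H](C(C)(C)C(=O)OC)CC[C@@]12OC2
F9 | step 7 | iodohydrin from F8 (C8 bears OH and CH2I) | CC=C(C)CC[C@@H]1[C@@](C)(CC(=O)OC)[C@@H](C(C)(C)C(=O)OC)CC[C@@]1(CI)O
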